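(The data stem from a simulated flask on assumed constants; the scatter is artificial.)

**Early times.** At early times target grew steadily in each run. I supposed that substrate and coupling partner react over the free catalyst to give target, and that target goes on over the same catalyst to over-reaction product. Both conversions should then scale with the charged c(free catalyst), which is mol% times c(substrate).

| setting | Thursday's | Tuesday's | Saturday's | epsilon | theta |
|---|---|---|---|---|---|
| substrate | 0.94 M | 2.1 M | 1.4 M | 1.4 M | 1.4 M |
| coupling partner | 0.95 equiv | 0.95 equiv | 0.95 equiv | 0.950 equiv | 0.950 equiv |
| free catalyst | 0.68 mol% | 0.68 mol% | 1.4 mol% | 0.68 mol% | 0.68 mol% |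
| remark | run made earlier | run made earlier | run made earlier |  |  |
| time |  |  |  | 12 h | 40 h |

| run | time / h | target / % |
|---|---|---|
| Thursday's | 1.00 | 6.0 |
| Thursday's | 2.00 | 11.0 |
| Thursday's | 4.00 | 19.2 |
| Thursday's | 8.00 | 32.2 |
| Thursday's | 15.0 | 40.5 |
| Tuesday's | 3.00 | 24.6 |
| Tuesday's | 6.00 | 40.5 |
| Tuesday's | 8.00 | 45.8 |
| Tuesday's | 12.0 | 46.3 |
| Tuesday's | 15.0 | 41.4 |
| Saturday's | 1.00 | 14.2 |
| Saturday's | 2.00 | 25.4 |
| Saturday's | 4.00 | 39.8 |
| Saturday's | 8.00 | 42.1 |
| Saturday's | 15.0 | 21.0 |

(standard deviation of a reading: 0.3 percentage points)

- which of the two there is more of at the end, epsilon (over-reaction product / target)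
- which of the two there is more of at the end, theta (over-reaction product / target)
- final target, as a percentage of the substrate charged, in epsilon
- final target, as a percentage of the substrate charged, in theta



**Main step.** I multiplied charged c(free catalyst) by time. Epsilon reaches 0.114 M·h, its catalyst dose. Thursday's first reading gives 9.39 /M/h of target per unit dose. Held straight, that line would give 107% in epsilon, more than the charge, and coupling partner, the limiting reagent at 0.950 equiv, caps target at that fraction.

**Substrate falling.** When I let the making of target slow as substrate falls, the figure became 65.7%.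

**Over-reaction.** Loss of target starts at zero and grows with target, while making shrinks with substrate, so I expected the two to cross. Tuesday's run shows the crossing: 45.8% at 8.00 h, 46.3% at 12.0 h, 41.4% at 15.0 h. Its 8.00 h reading has dose 0.114 M·h, the same as epsilon, so I expected about 45.8% there. The overlay is rough: Saturday's 8.00 h and Tuesday's 12.0 h stand 4.2 percentage points apart at nearby doses, against a scatter of 0.3 points.

Theta's dose is 0.381 M·h, beyond Saturday's last reading at 0.294 M·h. Read against dose, the last readings of Tuesday and Saturday give a logarithmic fall of target of 8.51 /M/h. Continued from Saturday's 21.0%, that gave me 10.0%.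

**The forecast.** It rested on the same ground, that “target curves overlay roughly when plotted against absolute catalyst concentration”. It put target ahead in epsilon at 45% (41% to 48%). In theta it put over-reaction product ahead, with target at 10% (3% to 19%).

**The flasks.** Epsilon gave target 44.2% and over-reaction product 17.8%. Theta gave target 11.1% and over-reaction product 79.4%.

    substrate + free catalyst ⇌ catalyst intermediate A (K = 2.20 /M, k = 0.734 /M/min)
    coupling partner + catalyst intermediate A → catalyst intermediate B (k = 0.495 /M/min)
    catalyst intermediate B ⇌ free catalyst + target (K = 3.60 M, k = 0.461 /min)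
    free catalyst + target → free catalyst + over-reaction product (k = 0.226 /M/min)

**Neighbour flask.** Both forecast values held, with epsilon at dose 0.114 M·h near Tuesday's reading. The neighbour is epsilon with 0.84 M of substrate, the same equivalents, loading and time, so its dose is 0.0685 M·h. That lies between Thursday's 8.00 h (dose 0.0511 M·h, 32.2%) and Saturday's 4.00 h (dose 0.0784 M·h, 39.8%), and interpolating gives 37.0%. The neighbour flask gave 36.2% target, with 53.9% of its substrate still unbound.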